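## Analysis of the target

Target **20** is a diterpenoid on a trans-fused hydroazulene. Ring A is a cyclopentene (C1–C5, C3=C4, methyl on C4). It is fused through C1–C5 to the seven-membered ring B (C1, C5, C6, C7, C8, C9, C10), which carries the exocyclic methylene C10=C18, a free secondary hydroxyl on C6 and, on C7, the oxolane ring C (O, C11–C14). C11 is quaternary (methyl, C7, O, C12); C14 carries the CMe2OAc group (C15).

There are six stereocentres: C1 (R) and C5 (S) with H1 and H5 trans, C6 (S), C7 (R), C11 (R) and C14 (S). The C6 hydroxyl is trans to the C5–C4 bond and cis to the C7–C11 bond; in the zigzag C5–C6–C7–C8 the hydroxyl and C11 are anti. On ring C the C7 and C15 substituents are cis.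

Sensitive points:
- The tertiary acetate sits beside a free secondary alcohol, so a late selective acylation would run the wrong way round.
- Under acid the C6 hydroxyl can add across C10=C18 to give a bridging ether.
- The 1,1-disubstituted olefin can migrate into ring B.
- C5 is allylic.

The hard part is the contiguous array C5–C6–C7–C11 ending in a quaternary carbon, together with the trans ring fusion and a seven-membered ring whose only unsaturation is exocyclic.

Two features invite the plan:
1. Once the C9–C10 bond is cut, C6(OH)–C7(H)(C11)–C8=C9 is an anti β-branched homoallylic alcohol. That is the retron of an (E)-γ-substituted allylboration in which the nucleophile already carries ring C.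
2. Ring A with C6, the C4 methyl, C10 and C18 has the carbon pattern of a monoterpene cyclohexenone after a one-carbon ring contraction. Ring C with C7 and C15–C17 is a cyclised acyclic monoterpene alcohol.

## Retrosynthetic reasoning

**C9–C10 (20 ⇒ 18).** The seven-membered ring is opened at the sp3–sp2 bond next to the methylene. This bond is chosen because it is remote from all stereocentres, and because an alkenyl triflate at C10 and a terminal olefin C8=C9 in **18** can be joined by hydroboration and intramolecular B-alkyl Suzuki–Miyaura coupling. That coupling creates C10=C18 as an exocyclic olefin directly and needs neither acid nor a protecting group on the C6 hydroxyl. The tertiary acetate is already in place, so the ring closure delivers **20**.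

**C6–C7 (18 ⇒ 16 + 6).** The anti homoallylic alcohol is cut into aldehyde **16** (ring A with C1, C5 and the alkenyl triflate) and the (E)-allylboronate **6** (ring C with C7–C9). The forward reaction must form the most congested bond of the molecule, set C6 and C7 together, and leave the vinyl group for the ring closure. A closed chair transition state gives the anti relationship from the (E) geometry; the aldehyde face is left to a chiral Brønsted acid and the α-stereocentre C5.

**Ring A (16 ⇒ 15 ⇒ 14 ⇒ 12 ⇒ 9 ⇒ 7).** The aldehyde comes from ester **15**, the alkenyl triflate from methyl ketone **14**, and the ketone from the isopropenyl group of **12**. Ester **12** is the ring-contracted form of the cyclohexenone **7**: a Wolff rearrangement of the α′-diazo ketone **9** moves the alkenyl carbon and turns the six-membered ring into ring A. The stereocentre of **7** becomes C1, the ring carbonyl carbon becomes C6, C3=C4 is already in place, and C5 settles trans to C1 by equilibration. Nine of the ten carbons of **7** end up in **20**.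

**Ring C (6 ⇒ 4 + 5 ⇒ 3 ⇒ 1).** The allylboronate is cut at the C7=C8 olefin (cross-metathesis of the vinyl group of **4** with **5**). Acetate **4** comes from alcohol **3**, and **3** from **1** by reagent-controlled epoxidation of the trisubstituted olefin and 5-exo opening by the tertiary hydroxyl. C11 is taken from **1**; C14 is set by the epoxidation catalyst.

## Alternatives that were turned down

**Alternative 1:** (the textbook route) Disconnection of the oxolane C14–O bond at the end: 5-exo opening of a 14,15-epoxide by the C11 tertiary hydroxyl of the triene diol A1, then acetylation. The hydroazulene would be built beforehand by ring-closing metathesis and carbonyl methylenation at C10. Forward key step: site-selective epoxidation of the C14=C15 olefin of A1 and acid-mediated cyclisation. Turned down because: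
- A1 has three olefins of similar nucleophilicity (C3=C4, C10=C18, C14=C15).
- C11 would have to be set by addition of a homoprenyl nucleophile to an acetyl group on C7, with weak 1,2-induction.
- The acid needed for cyclisation also lets the C6 hydroxyl add to C10=C18.
- The end game must acylate the tertiary C15 hydroxyl beside the secondary C6 hydroxyl, which costs protecting-group steps.

**Alternative 2:** Disconnection of C5–C6, reading C6(OH)–C5–C4=C3 as the retron of a type-1 intramolecular carbonyl-ene reaction of aldehyde A2 (C6 aldehyde tethered through C7–C10 to C1 of a 3-methylcyclopent-2-enyl group, C10 masked as a dithiane). Forward key step: Me2AlCl-promoted ene cyclisation that closes ring B, sets C5 and C6, moves the olefin from C4=C5 to C3=C4 and frees the C6 hydroxyl. Turned down because: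
- C10 cannot be carried as the methylene: a 5-substituted hex-5-enal would close the six-membered ring by the type-2 ene reaction first. Mask, unmasking and methylenation cost three steps.
- A tether-delivered attack on the cyclopentene is expected on the face syn to the C1 substituent, giving the cis ring fusion.
- A2 needs separate asymmetric constructions of C1 and C7.

**Alternative 3:** Disconnection of C1–C10 and C5–C6 as a (5+2) annulation on cyclopent-2-enone: rhodium-catalysed asymmetric conjugate addition of a C10 alkenylboron reagent that carries the C6 aldehyde, with the C5 enolate closing ring B by aldol addition to give the hydroxy ketone A3. Turned down because: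
- The alkenyl-metal intermediate can add to its own tethered aldehyde through a five-membered transition state faster than to the enone.
- A stepwise version loses the regiodefined C5 enolate.
- A3 is a β-hydroxy ketone prone to retro-aldol cleavage and elimination, and still needs protection, regioselective enol triflate formation towards C3, methyl coupling and deprotection to reach C3=C4.

Key step: step 9

Remarks on the chemistry:
- The locants C1–C18 used throughout are those defined in the analysis; for intermediates they name the target atom that the carbon becomes.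
- Commercial (R)-linalool and (R)-carvone are assumed to be of high enantiomeric purity.
- In step 10 the hindered C6 hydroxyl may consume part of the excess borane as a borinate that is hydrolysed on work-up.

## Route

Step 1
Reactants: 1 (3R)-3,7-dimethylocta-1,6-dien-3-ol [(R)-linalool]
Product: 3 2-[(2S,5R)-5-ethenyl-5-methyloxolan-2-yl]propan-2-ol, via epoxy alcohol 2 (not isolated)
Conditions: D-fructose-derived Shi ketone (30 mol %), Oxone (2KHSO5·KHSO4·K2SO4), K2CO3, Bu4NHSO4, MeCN/dimethoxymethane/aq. buffer pH 10.5, 0 °C; extract; then camphorsulfonic acid (10 mol %), CH2Cl2, 0 °C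
Reagents that add atoms: Oxone (potassium peroxymonosulfate, one oxygen atom), [K+].[O-]S(=O)(=O)OO
Why: Shi epoxidation attacks only the electron-rich trisubstituted olefin, and the D-fructose-derived ketone should give the (R)-epoxide at C14. Acid-catalysed 5-exo opening by the C11 hydroxyl with inversion then sets C14 (S), while C11 is retained from 1. The six-membered (6-endo) ether and any diastereomer from residual (S)-linalool should be separable here.

Step 2
Reactants: 3 2-[(2S,5R)-5-ethenyl-5-methyloxolan-2-yl]propan-2-ol
Product: 4 2-[(2S,5R)-5-ethenyl-5-methyloxolan-2-yl]propan-2-yl acetate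
Conditions: Ac2O, Et3N, DMAP, CH2Cl2, 40 °C
Reagents that add atoms: acetic anhydride, CC(=O)OC(C)=O
Why: DMAP-catalysed acylation of the only hydroxyl group installs the tertiary acetate before any secondary alcohol exists, so no later differentiation is needed. No stereocentre is touched.

Step 3
Reactants: 4 2-[(2S,5R)-5-ethenyl-5-methyloxolan-2-yl]propan-2-yl acetate; 5 4,4,5,5-tetramethyl-2-(prop-2-en-1-yl)-1,3,2-dioxaborolane (allylboronic acid pinacol ester, 3 equiv)
Product: 6 2-[(2S,5R)-5-methyl-5-[(1E)-3-(4,4,5,5-tetramethyl-1,3,2-dioxaborolan-2-yl)prop-1-en-1-yl]oxolan-2-yl]propan-2-yl acetate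
Conditions: second-generation Hoveyda–Grubbs catalyst (5 mol %), CH2Cl2, 40 °C
Reagents that add atoms: none
Why: Olefin cross-metathesis of a vinyl group on a quaternary carbon (which does not homodimerise) with an excess of the rapidly reacting allylboronate should give the cross product. The bulk of C11 should enforce the (E) geometry that step 9 translates into the C7 configuration.

Step 4
Reactants: 7 (5R)-2-methyl-5-(prop-1-en-2-yl)cyclohex-2-en-1-one [(R)-carvone]
Product: 9 (5S)-6-diazo-2-methyl-5-(prop-1-en-2-yl)cyclohex-2-en-1-one, via trifluoroacetyl ketone 8 (not isolated)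
Conditions: LiN(SiMe3)2, THF, −78 °C; CF3CO2CH2CF3; then MsN3, Et3N, H2O (1 equiv), MeCN, rt
Reagents that add atoms: methanesulfonyl azide, CS(=O)(=O)N=[N+]=[N-]; 2,2,2-trifluoroethyl trifluoroacetate, O=C(OCC(F)(F)F)C(F)(F)F (its trifluoroacetyl group is carried only in 8)
Why: Kinetic α′-deprotonation and trifluoroacetylation activate the future C5 for detrifluoroacetylative diazo transfer, the standard way to α′-diazo enones. The stereocentre (future C1) is not involved.

Step 5
Reactants: 9 (5S)-6-diazo-2-methyl-5-(prop-1-en-2-yl)cyclohex-2-en-1-one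
Product: 12 methyl (1S,5R)-2-methyl-5-(prop-1-en-2-yl)cyclopent-2-ene-1-carboxylate, via ketene 10 (not isolated), via cis ester 11 (not isolated)
Conditions: hν (Pyrex filter), MeOH, 0 °C to rt; then NaOMe (10 mol %), MeOH, 0 °C, AcOH quench
Reagents that add atoms: methanol, CO
Why: Photochemical Wolff rearrangement shifts the alkenyl carbon (future C4) to the carbene carbon (future C5) and contracts the ring to ketene 10, which methanol traps as the β,γ-unsaturated ester with C3=C4 in place. Brief methoxide equilibration of the epimerisable C5 funnels the kinetic cis/trans mixture into the trans ester (C5 S), which is the later trans ring fusion.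

Step 6
Reactants: 12 methyl (1S,5R)-2-methyl-5-(prop-1-en-2-yl)cyclopent-2-ene-1-carboxylate
Product: 14 methyl (1S,5R)-5-acetyl-2-methylcyclopent-2-ene-1-carboxylate, via diol 13 (not isolated)
Conditions: K2OsO4·2H2O (2 mol %), NaIO4, 2,6-lutidine, 1,4-dioxane/H2O, 0 °C to rt
Reagents that add atoms: sodium periodate, [Na+].[O-]I(=O)(=O)=O; water, O
Why: Lemieux–Johnson cleavage should take the unhindered 1,1-disubstituted olefin in preference to the trisubstituted ring olefin, which is flanked by the ester-bearing carbon. This turns the isopropenyl group into the C10 acetyl group, with the methyl being the future C18. Buffered conditions leave C1 and C5 untouched.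

Step 7
Reactants: 14 methyl (1S,5R)-5-acetyl-2-methylcyclopent-2-ene-1-carboxylate
Product: 15 methyl (1S,5R)-2-methyl-5-[1-(trifluoromethanesulfonyloxy)ethenyl]cyclopent-2-ene-1-carboxylate
Conditions: KN(SiMe3)2 (1.05 equiv), THF, −78 °C; then Comins' reagent, −78 °C
Reagents that add atoms: N-(5-chloropyridin-2-yl)-1,1,1-trifluoro-N-(trifluoromethanesulfonyl)methanesulfonamide (Comins' reagent), O=S(=O)(N(c1ccc(Cl)cn1)S(=O)(=O)C(F)(F)F)C(F)(F)F
Why: Kinetic deprotonation by the bulky amide base occurs at the methyl group rather than at the tertiary C1–H or C5–H, and O-triflation at −78 °C traps the terminal enolate as the 2-triflyloxy-1-alkene (C10=C18). Staying under kinetic control keeps C1 and C5 from equilibrating.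

Step 8
Reactants: 15 methyl (1S,5R)-2-methyl-5-[1-(trifluoromethanesulfonyloxy)ethenyl]cyclopent-2-ene-1-carboxylate
Product: 16 1-[(1R,2S)-2-formyl-3-methylcyclopent-3-en-1-yl]ethenyl trifluoromethanesulfonate
Conditions: iBu2AlH (1.1 equiv), CH2Cl2, −78 °C; MeOH, then aq. Rochelle salt; used crude at once
Reagents that add atoms: none
Why: Partial reduction of the α-branched methyl ester stops at the tetrahedral aluminium hemiacetal at −78 °C and releases the C6 aldehyde on work-up; the alkenyl triflate is inert to the hydride. The β,γ-unsaturated aldehyde is not stored, so C5 is not given time to epimerise or the olefin to conjugate.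

Step 9
Reactants: 16 1-[(1R,2S)-2-formyl-3-methylcyclopent-3-en-1-yl]ethenyl trifluoromethanesulfonate; 6 2-[(2S,5R)-5-methyl-5-[(1E)-3-(4,4,5,5-tetramethyl-1,3,2-dioxaborolan-2-yl)prop-1-en-1-yl]oxolan-2-yl]propan-2-yl acetate
Product: 18 2-[(2S,5R)-5-[(1S,2R)-1-hydroxy-1-[(1S,5R)-2-methyl-5-[1-(trifluoromethanesulfonyloxy)ethenyl]cyclopent-2-en-1-yl]but-3-en-2-yl]-5-methyloxolan-2-yl]propan-2-yl acetate, via pinacol borate 17 (not isolated)
Conditions: (R)-TRIP [(R)-3,3′-bis(2,4,6-triisopropylphenyl)-1,1′-binaphthyl-2,2′-diyl hydrogen phosphate] (5 mol %), 4 Å MS, toluene, −30 to 0 °C; then aq. NaHCO3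
Reagents that add atoms: none
Why: The aldehyde oxygen binds to boron and the allyl group is transferred through a closed six-membered chair (Zimmerman–Traxler type) with allylic transposition; the closest known reaction type is the chiral phosphoric acid-catalysed crotylboration of aldehydes with pinacol (E)-crotylboronates, where the acid activates the boronate by hydrogen bonding to a pinacol oxygen. No ring is closed here: the step forms C6–C7, joins the two terpene-derived halves and unmasks the C8=C9 vinyl group for step 10. C7 is controlled by the (E) geometry of 6: C11 and the aldehyde residue are both pseudo-equatorial in the chair, which fixes the anti relationship between the C6 hydroxyl and the C7–C11 bond. C6 is controlled by the aldehyde face: (R)-TRIP is the antipode expected to direct the allyl group to the Re face. The substrate should act in the same sense, because H5 must point towards the bulky C11 group to avoid a syn-pentane contact, which leaves the sp3 carbon C1 anti to the forming bond and the flat sp2 carbon C4 gauche. The step needs γ-regioselectivity (inherent to allylboronates), anti diastereoselectivity (secured by the olefin geometry from step 3) and Re-face selectivity (catalyst plus Felkin-type bias). It also needs C5 to stay intact, which the non-basic medium and low temperature should secure. C1, C5, C11 and C14 are not touched, and the tertiary acetate and alkenyl triflate are inert.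

Step 10
Reactants: 18 2-[(2S,5R)-5-[(1S,2R)-1-hydroxy-1-[(1S,5R)-2-methyl-5-[1-(trifluoromethanesulfonyloxy)ethenyl]cyclopent-2-en-1-yl]but-3-en-2-yl]-5-methyloxolan-2-yl]propan-2-yl acetate
Product: 20 2-[(2S,5R)-5-[(3aS,4S,5R,8aR)-4-hydroxy-3-methyl-8-methylidene-1,3a,4,5,6,7,8,8a-octahydroazulen-5-yl]-5-methyloxolan-2-yl]propan-2-yl acetate, via alkylborane 19 (not isolated)
Conditions: 9-BBN dimer (2.6 equiv B–H), THF, 0 °C to rt; then Pd(dppf)Cl2 (10 mol %), AsPh3 (10 mol %), Cs2CO3, DMF/THF/H2O, 0.005 M, 50 °C
Reagents that add atoms: none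
Why: 9-BBN adds only to the monosubstituted C8=C9 olefin, with boron at C9; the trisubstituted ring olefin and the electron-poor enol triflate are too slow. Oxidative addition of zerovalent palladium into the C10–OTf bond, base-assisted transmetalation and reductive elimination (intramolecular B-alkyl Suzuki–Miyaura coupling) then close ring B at C9–C10 and leave C10=C18 exocyclic. The basic, acid-free medium protects the C6 hydroxyl/C10 methylene pair and the tertiary acetate, and no stereocentre is created or touched.

## Compound list

1 | (3R)-3,7-dimethylocta-1,6-dien-3-ol [(R)-linalool] | C=C[C@](C)(O)CCC=C(C)C | starting material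
2 | (3R)-5-[(2R)-3,3-dimethyloxiran-2-yl]-3-methylpent-1-en-3-ol | C=C[C@](C)(O)CC[C@H]1OC1(C)C | intermediate (not isolated)
3 | 2-[(2S,5R)-5-ethenyl-5-methyloxolan-2-yl]propan-2-ol | C=C[C@@]1(C)CC[C@@H](C(C)(C)O)O1 | intermediate
4 | 2-[(2S,5R)-5-ethenyl-5-methyloxolan-2-yl]propan-2-yl acetate | C=C[C@@]1(C)CC[C@@H](C(C)(C)OC(C)=O)O1 | intermediate
5 | 4,4,5,5-tetramethyl-2-(prop-2-en-1-yl)-1,3,2-dioxaborolane | C=CCB1OC(C)(C)C(C)(C)O1 | starting material
6 | 2-[(2S,5R)-5-methyl-5-[(1E)-3-(4,4,5,5-tetramethyl-1,3,2-dioxaborolan-2-yl)prop-1-en-1-yl]oxolan-2-yl]propan-2-yl acetate | CC1(C)OB(C/C=C/[C@@]2(C)CC[C@@H](C(C)(C)OC(C)=O)O2)OC1(C)C | intermediate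
7 | (5R)-2-methyl-5-(prop-1-en-2-yl)cyclohex-2-en-1-one [(R)-carvone] | CC1=CC[C@H](CC1=O)C(C)=C | starting material
8 | (5R)-2-methyl-5-(prop-1-en-2-yl)-6-(trifluoroacetyl)cyclohex-2-en-1-one (present as its enolate; C6 not defined) | CC1=CC[C@H](C(C(=O)C(F)(F)F)C1=O)C(C)=C | intermediate (not isolated)
9 | (5S)-6-diazo-2-methyl-5-(prop-1-en-2-yl)cyclohex-2-en-1-one | CC1=CC[C@H](C(=[N+]=[N-])C1=O)C(C)=C | intermediate
10 | [(5S)-2-methyl-5-(prop-1-en-2-yl)cyclopent-2-en-1-ylidene]methanone (ketene) | O=C=C1C(C)=CC[C@H]1C(C)=C | intermediate (not isolated)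
11 | methyl (1R,5R)-2-methyl-5-(prop-1-en-2-yl)cyclopent-2-ene-1-carboxylate (cis) | COC(=O)[C@H]1C(C)=CC[C@H]1C(C)=C | intermediate (not isolated)
12 | methyl (1S,5R)-2-methyl-5-(prop-1-en-2-yl)cyclopent-2-ene-1-carboxylate (trans) | COC(=O)[C@@H]1C(C)=CC[C@H]1C(C)=C | intermediate
13 | methyl (1S,5R)-5-(1,2-dihydroxypropan-2-yl)-2-methylcyclopent-2-ene-1-carboxylate (carbinol centre not defined) | COC(=O)[C@@H]1C(C)=CC[C@H]1C(C)(O)CO | intermediate (not isolated)
14 | methyl (1S,5R)-5-acetyl-2-methylcyclopent-2-ene-1-carboxylate | COC(=O)[C@@H]1C(C)=CC[C@H]1C(C)=O | intermediate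
15 | methyl (1S,5R)-2-methyl-5-[1-(trifluoromethanesulfonyloxy)ethenyl]cyclopent-2-ene-1-carboxylate | COC(=O)[C@@H]1C(C)=CC[C@H]1C(=C)OS(=O)(=O)C(F)(F)F | intermediate
16 | 1-[(1R,2S)-2-formyl-3-methylcyclopent-3-en-1-yl]ethenyl trifluoromethanesulfonate | O=C[C@@H]1C(C)=CC[C@H]1C(=C)OS(=O)(=O)C(F)(F)F | intermediate
17 | pinacol borate ester of 18 (C6–O–B) | C=C[C@@H]([C@@]1(C)CC[C@@H](C(C)(C)OC(C)=O)O1)[C@@H](OB1OC(C)(C)C(C)(C)O1)[C@@H]1C(C)=CC[C@H]1C(=C)OS(=O)(=O)C(F)(F)F | intermediate (not isolated)
18 | 2-[(2S,5R)-5-[(1S,2R)-1-hydroxy-1-[(1S,5R)-2-methyl-5-[1-(trifluoromethanesulfonyloxy)ethenyl]cyclopent-2-en-1-yl]but-3-en-2-yl]-5-methyloxolan-2-yl]propan-2-yl acetate | C=C[C@@H]([C@@]1(C)CC[C@@H](C(C)(C)OC(C)=O)O1)[C@@H](O)[C@@H]1C(C)=CC[C@H]1C(=C)OS(=O)(=O)C(F)(F)F | intermediate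
19 | B-alkyl-9-borabicyclo[3.3.1]nonane adduct of 18 (boron on C9) | C1CCC2CCCC1B2CC[C@@H]([C@@]1(C)CC[C@@H](C(C)(C)OC(C)=O)O1)[C@@H](O)[C@@H]1C(C)=CC[C@H]1C(=C)OS(=O)(=O)C(F)(F)F | intermediate (not isolated)
20 | 2-[(2S,5R)-5-[(3aS,4S,5R,8aR)-4-hydroxy-3-methyl-8-methylidene-1,3a,4,5,6,7,8,8a-octahydroazulen-5-yl]-5-methyloxolan-2-yl]propan-2-yl acetate | C=C1CC[C@@H]([C@@]2(C)CC[C@@H](C(C)(C)OC(C)=O)O2)[C@@H](O)[C@@H]2C(C)=CC[C@@H]12 | target

## Step count and least certain steps

Total step count: 10 (steps 1–3 for the ring C half, steps 4–8 for the ring A half, steps 9 and 10 for union and ring closure).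
Longest linear sequence: 7 steps (7 → 9 → 12 → 14 → 15 → 16 → 18 → 20).

**Step 9 (key step).** Most likely to go wrong: poor facial selectivity at the aldehyde if catalyst and α-stereocentre C5 turn out to be mismatched, or slow addition of two hindered partners that gives C5 time to epimerise or the olefin to conjugate. Fallback, setting out from 4 and 16 and coming back at 18: cross-metathesis of 4 with (E)-1,4-dibromobut-2-ene (second-generation Hoveyda–Grubbs catalyst) should give 2-[(2S,5R)-5-[(1E)-3-bromoprop-1-en-1-yl]-5-methyloxolan-2-yl]propan-2-yl acetate F1. Treating F1 and 16 with CrCl2 in THF at room temperature (Nozaki–Hiyama allylation; the alkenyl triflate is inert without a nickel co-catalyst) generates the more nucleophilic allylchromium species in the presence of the aldehyde. It adds through a closed chair with anti selectivity whatever the olefin geometry, the aldehyde face being chosen by the substrate alone, and gives 18.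

**Step 10.** Most likely to go wrong: intermolecular coupling and protodeboronation outrunning the slow closure of a seven-membered ring, so that transmetalation never occurs within one molecule. Fallback, setting out from 18 and coming back at 20:
- Hydroboration as in step 10 followed by NaBO3·4H2O should give the primary alcohol 2-[(2S,5R)-5-[(1S,2R)-1,4-dihydroxy-1-[(1S,5R)-2-methyl-5-[1-(trifluoromethanesulfonyloxy)ethenyl]cyclopent-2-en-1-yl]butan-2-yl]-5-methyloxolan-2-yl]propan-2-yl acetate F2.
- I2, PPh3 and imidazole convert only the primary hydroxyl into the iodide 2-[(2S,5R)-5-[(1S,2R)-1-hydroxy-4-iodo-1-[(1S,5R)-2-methyl-5-[1-(trifluoromethanesulfonyloxy)ethenyl]cyclopent-2-en-1-yl]butan-2-yl]-5-methyloxolan-2-yl]propan-2-yl acetate F3.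
- A nickel-catalysed reductive cross-electrophile coupling of the alkyl iodide with the alkenyl triflate (NiBr2·glyme, 4,4′-di-tert-butyl-2,2′-bipyridine, Mn powder, DMA, high dilution) then forms C9–C10 through an alkyl radical captured at nickel, a mechanism that does not depend on boron-to-palladium transfer, and gives 20.

**Step 5.** Most likely to go wrong: trapping of the vinylketene at the γ-position, or drift of the C3=C4 olefin into conjugation with the ester during the base-mediated cis-to-trans equilibration.

**Step 6.** Most likely to go wrong: competing dihydroxylation and cleavage of the ring olefin C3=C4. Fallback, setting out from 7 and coming back at 14, in which the cleavage is done while the only other olefin is the deactivated enone: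
- Ozonolysis of 7 (O3, CH2Cl2/MeOH, −78 °C; Me2S) should give (5R)-5-acetyl-2-methylcyclohex-2-en-1-one F4.
- Ethane-1,2-diol and TsOH protect the saturated ketone as (5R)-2-methyl-5-(2-methyl-1,3-dioxolan-2-yl)cyclohex-2-en-1-one F5.
- The conditions of step 4 give (5R)-6-diazo-2-methyl-5-(2-methyl-1,3-dioxolan-2-yl)cyclohex-2-en-1-one F6.
- The conditions of step 5 give methyl (1S,5R)-2-methyl-5-(2-methyl-1,3-dioxolan-2-yl)cyclopent-2-ene-1-carboxylate F7.
- PPTS in aqueous acetone releases 14.

## Further compounds

F1 | step 9 | 2-[(2S,5R)-5-[(1E)-3-bromoprop-1-en-1-yl]-5-methyloxolan-2-yl]propan-2-yl acetate | BrC/C=C/[C@@]1(C)CC[C@@H](C(C)(C)OC(C)=O)O1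
F2 | step 10 | 2-[(2S,5R)-5-[(1S,2R)-1,4-dihydroxy-1-[(1S,5R)-2-methyl-5-[1-(trifluoromethanesulfonyloxy)ethenyl]cyclopent-2-en-1-yl]butan-2-yl]-5-methyloxolan-2-yl]propan-2-yl acetate | OCC[C@@H]([C@@]1(C)CC[C@@H](C(C)(C)OC(C)=O)O1)[C@@H](O)[C@@H]1C(C)=CC[C@H]1C(=C)OS(=O)(=O)C(F)(F)F
F3 | step 10 | 2-[(2S,5R)-5-[(1S,2R)-1-hydroxy-4-iodo-1-[(1S,5R)-2-methyl-5-[1-(trifluoromethanesulfonyloxy)ethenyl]cyclopent-2-en-1-yl]butan-2-yl]-5-methyloxolan-2-yl]propan-2-yl acetate | ICC[C@@H]([C@@]1(C)CC[C@@H](C(C)(C)OC(C)=O)O1)[C@@H](O)[C@@H]1C(C)=CC[C@H]1C(=C)OS(=O)(=O)C(F)(F)F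
F4 | step 6 | (5R)-5-acetyl-2-methylcyclohex-2-en-1-one | CC1=CC[C@H](CC1=O)C(C)=O
F5 | step 6 | (5R)-2-methyl-5-(2-methyl-1,3-dioxolan-2-yl)cyclohex-2-en-1-one | CC1=CC[C@H](CC1=O)C1(C)OCCO1
F6 | step 6 | (5R)-6-diazo-2-methyl-5-(2-methyl-1,3-dioxolan-2-yl)cyclohex-2-en-1-one | CC1=CC[C@H](C(=[N+]=[N-])C1=O)C1(C)OCCO1
F7 | step 6 | methyl (1S,5R)-2-methyl-5-(2-methyl-1,3-dioxolan-2-yl)cyclopent-2-ene-1-carboxylate | COC(=O)[C@@H]1C(C)=CC[C@H]1C1(C)OCCO1
A1 | alternative 1 | (3aS,4S,5R,8aR)-5-[(2R)-2-hydroxy-6-methylhept-5-en-2-yl]-3-methyl-8-methylidene-1,3a,4,5,6,7,8,8a-octahydroazulen-4-ol | C=C1CC[C@@H]([C@](C)(O)CCC=C(C)C)[C@@H](O)[C@@H]2C(C)=CC[C@@H]12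
A2 | alternative 2 | 2-[(2S,5R)-5-methyl-5-[(2S)-4-[2-[(1R)-3-methylcyclopent-2-en-1-yl]-1,3-dithian-2-yl]-1-oxobutan-2-yl]oxolan-2-yl]propan-2-yl acetate | O=C[C@@H](CCC1(SCCCS1)[C@@H]1CCC(C)=C1)[C@@]1(C)CC[C@@H](C(C)(C)OC(C)=O)O1
A3 | alternative 3 | 2-[(2S,5R)-5-[(3aR,4R,5R,8aR)-4-hydroxy-8-methylidene-3-oxodecahydroazulen-5-yl]-5-methyloxolan-2-yl]propan-2-yl acetate (C4 ketone in ring A, no C4 methyl) | C=C1CC[C@@H]([C@@]2(C)CC[C@@H](C(C)(C)OC(C)=O)O2)[C@@H](O)[C@@H]2C(=O)CC[C@@H]12
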